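The C40 skeleton is cut at the central C15=C15' alkene into two C20 halves, each built as an allylic electrophile and joined through sulfur. One operation, Ramberg–Bäcklund extrusion, then turns the C15–SO2–C15' bridge into the fully conjugated C15=C15' bond. The step exploits the two allylic CH2 groups C15 and C15' flanking the sulfone, C15 being further acidified through the C9–C14 triene by the C8 ketone. Ring A carries its C3 ketone as a dioxolane and ring B its C3' hydroxyl as a TBS ether, so only C15 and C15' respond to base and halogen donor. The precursor is thus a bis(C20-allyl) sulfone.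

Key step: step 17

Remarks on the chemistry:
- Carotenoid numbering is used (ring A C1–C6 with the C3 ketone, chain C7–C15, primed locants for the ring B half). "6Z" means that C8 lies cis to C5 across C6=C7.
- The sulfone and its extrusion product carry the C3' hydroxyl as a TBS ether, because a free alkoxide would intercept the difluorocarbene released by the halogen donor.
- The ring B sulfur is brought in as a sulfinate at the sulfone oxidation level, so no oxidant meets the polyenes.
- The two halves receive their C5 unit differently. Ring A holds the C8 ketone, so its C13–C15 end must arrive at the alcohol oxidation level (acetoxy ylide). Ring B holds no carbonyl, so the ester phosphonate followed by hydride reduction is used there.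
- Assumption: phosphonate 20 is taken as the commercial E-enriched reagent; both of its geometric isomers should give the same delocalised anion.

Step 1
Reactants: 1 ketoisophorone
Product: 2 ketoisophorone 4-(ethylene ketal) (7,9,9-trimethyl-1,4-dioxaspiro[4.5]dec-6-en-8-one)
Conditions: ethylene glycol, p-TsOH (cat.), benzene, reflux, azeotropic removal of water
Reagents that add atoms: ethylene glycol, OCCO
Why: Acid-catalysed ketalisation should be site-selective for the carbonyl between CH= and CH2 (future C3), since the other carbonyl is shielded by the gem-dimethyl carbon and the methyl-bearing alkene carbon; the alkene stays conjugated to the remaining ketone, so it should not migrate.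

Step 2
Reactants: 2 ketoisophorone 4-(ethylene ketal); 3 (E)-3-methylpent-2-en-4-yn-1-ol
Product: 5 racemic C6 propargylic diol, via dilithio alkoxide-acetylide 4 (not isolated)
Conditions: 3, n-BuLi (2 equiv), THF, −78 → −20 °C; then 2, −78 → 0 °C; H2O
Reagents that add atoms: none
Why: Acetylide 1,2-addition to a non-enolisable ketone (future C6) forms C6–C7, the alkoxide half of the dianion needing no protection; the new carbinol centre is racemic and is erased in step 3.

Step 3
Reactants: 5 racemic C6 propargylic diol
Product: 6 (6Z,9E) ring A C15 hydroxy dienone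
Conditions: Ph3PAuNTf2 (2 mol %), MeOH (1 equiv), toluene, rt; separation of the C6=C7 isomers on silica
Reagents that add atoms: none
Why: Meyer–Schuster rearrangement, in which cationic gold activates the alkyne and a formal 1,3-shift of the C6 hydroxyl gives an allenol that tautomerises to the C6=C7–C8(=O) enone, while the E geometry of C9=C10 keeps the primary hydroxyl out of reach of the alkyne; the C6=C7 geometry is not set kinetically, so both isomers are expected, the 6Z isomer (H7 beside the C1 methyls, to be confirmed by NOE) is taken on and the 6E isomer is re-equilibrated (I2 cat., light) and recycled.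

Step 4
Reactants: 6 (6Z,9E) ring A C15 hydroxy dienone
Product: 7 (6Z,9E) ring A C15 keto aldehyde
Conditions: MnO2, CH2Cl2, rt
Reagents that add atoms: none
Why: Chemoselective MnO2 oxidation of the only alcohol (primary, allylic) to the enal; ketone, dioxolane and both alkene geometries should be untouched.

Step 5
Reactants: 8 (E)-4-chloro-3-methylbut-2-en-1-yl acetate
Product: 9 [(E)-4-acetoxy-2-methylbut-2-en-1-yl]tributylphosphonium chloride
Conditions: PBu3, MeCN, rt → 50 °C, argon
Reagents that add atoms: tributylphosphine, CCCCP(CCCC)CCCC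
Why: SN2 quaternisation of a primary allylic chloride by a trialkylphosphine; the acetate and the E alkene (future C13=C14) are not involved.

Step 6
Reactants: 7 (6Z,9E) ring A C15 keto aldehyde; 9 [(E)-4-acetoxy-2-methylbut-2-en-1-yl]tributylphosphonium chloride
Product: 12 ring A C20 allylic alcohol, via tributylphosphonium ylide 10 (not isolated), via ring A C20 acetate 11 (not isolated)
Conditions: 9, KN(SiMe3)2, THF, −78 °C; then 7, −78 → 0 °C; then K2CO3, MeOH, rt
Reagents that add atoms: none
Why: Wittig olefination at the aldehyde (far more electrophilic than the hindered cross-conjugated C8 ketone) forms C11=C12, allylic trialkylphosphonium ylides being E-selective with aldehydes, and methanolysis of the acetate in the same flask frees the C15 alcohol; the ylide is made cold and trapped at once to forestall 1,4-loss of acetate.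

Step 7
Reactants: 12 ring A C20 allylic alcohol
Product: 13 ring A C20 allylic bromide
Conditions: CBr4, PPh3, CH2Cl2, −30 °C
Reagents that add atoms: carbon tetrabromide, BrC(Br)(Br)Br
Why: Appel reaction under neutral conditions replaces the primary allylic hydroxyl by bromide through SN2 at C15; conjugation to the C8 ketone disfavours ionisation and the dioxolane sees no acid.

Step 8
Reactants: 14 (4R,6R)-4-hydroxy-2,2,6-trimethylcyclohexanone (actinol)
Product: 15 (4R,6R)-4-(tert-butyldimethylsilyloxy)-2,2,6-trimethylcyclohexanone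
Conditions: TBSCl, imidazole, DMF, rt
Reagents that add atoms: tert-butyldimethylsilyl chloride, CC(C)(C)[Si](C)(C)Cl
Why: Standard silylation of the secondary alcohol; the TBS ether should withstand every basic and hydride step up to and including the extrusion and fall in the final acid step.

Step 9
Reactants: 15 (4R,6R)-4-(tert-butyldimethylsilyloxy)-2,2,6-trimethylcyclohexanone
Product: 17 (R)-4-(tert-butyldimethylsilyloxy)-2,6,6-trimethylcyclohex-1-en-1-yl triflate, via lithium enolate 16 (not isolated)
Conditions: LiN(i-Pr)2, THF, −78 → 0 °C; then PhNTf2, −78 °C → rt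
Reagents that add atoms: N-phenylbis(trifluoromethanesulfonimide), O=S(=O)(N(c1ccccc1)S(=O)(=O)C(F)(F)F)C(F)(F)F
Why: Enol triflate formation, in which the ketone has a single enolisable α-hydrogen (at the methyl-bearing carbon) so only the tetrasubstituted enolate can form and O-sulfonylation fixes the future C5'=C6' alkene; that methine centre is erased on purpose and the silyloxy carbon (future C3', R) is untouched.

Step 10
Reactants: 17 (R)-4-(tert-butyldimethylsilyloxy)-2,6,6-trimethylcyclohex-1-en-1-yl triflate; 3 (E)-3-methylpent-2-en-4-yn-1-ol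
Product: 18 ring B C15 enynol (E)
Conditions: Pd(PPh3)4 (cat.), CuI (cat.), i-Pr2NH, DMF, rt
Reagents that add atoms: none
Why: Sonogashira coupling of the vinyl triflate with the terminal alkyne forms C6'–C7' with the ring alkene already in place, so no dehydration is needed; the free hydroxyl and the E alkene are tolerated.

Step 11
Reactants: 18 ring B C15 enynol
Product: 19 ring B C15 ynenal (E)
Conditions: MnO2, CH2Cl2, rt
Reagents that add atoms: none
Why: Chemoselective MnO2 oxidation of the primary allylic alcohol; the silyl ether and the alkyne should be inert.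

Step 12
Reactants: 19 ring B C15 ynenal; 20 ethyl (E)-4-(diethoxyphosphoryl)-3-methylbut-2-enoate
Product: 22 ring B C20 ethyl ester, via lithium phosphonate anion 21 (not isolated)
Conditions: 20, n-BuLi, DMPU, THF, −78 °C; then 19, −78 → 0 °C
Reagents that add atoms: none
Why: Horner–Wadsworth–Emmons olefination, in which the ester-stabilised phosphonate anion adds to the aldehyde and the oxaphosphetane collapses to the E alkene C11'=C12'; low temperature with DMPU should keep C13'=C14' E, and any 13'Z isomer is removed by chromatography.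

Step 13
Reactants: 22 ring B C20 ethyl ester
Product: 23 ring B C20 allylic alcohol
Conditions: i-Bu2AlH (2.2 equiv), CH2Cl2, −78 °C; aq. potassium sodium tartrate
Reagents that add atoms: none
Why: 1,2-Reduction of the conjugated ester by two hydride equivalents gives the C15' allylic alcohol; the silyl ether, the alkyne and the alkene geometries should not be affected at −78 °C.

Step 14
Reactants: 23 ring B C20 allylic alcohol
Product: 24 ring B C20 allylic bromide
Conditions: CBr4, PPh3, CH2Cl2, −40 °C; used at once
Reagents that add atoms: carbon tetrabromide, BrC(Br)(Br)Br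
Why: Appel reaction at low temperature gives the primary allylic bromide by SN2 at C15'; the alkyne makes the polyenyl cation less accessible than in a retinyl system, and the bromide is used without storage.

Step 15
Reactants: 24 ring B C20 allylic bromide
Product: 25 ring B C20 sulfone ester (methyl 3-sulfonylpropanoate)
Conditions: NaO2SCH2CH2CO2Me, DMSO, rt, dark
Reagents that add atoms: sodium 3-methoxy-3-oxopropane-1-sulfinate, COC(=O)CCS(=O)[O-].[Na+]
Why: S-alkylation of a sulfinate by the allylic bromide (SN2 at C15') installs sulfur already at the sulfone oxidation level, and the ester arm is a releasable handle.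

Step 16
Reactants: 25 ring B C20 sulfone ester; 13 ring A C20 allylic bromide
Product: 27 TBS-protected C3-dioxolane bis(C20-allyl) sulfone, via ring B C20 sodium sulfinate 26 (not isolated)
Conditions: 25, NaOMe (1 equiv), THF/MeOH, 0 °C → rt; concentrate; then 13, DMF, 0 °C → rt
Reagents that add atoms: none
Why: Retro-Michael (E1cB) cleavage of the β-sulfonyl ester releases the allylic sulfinate, kept as its sodium salt because free allylic sulfinic acids lose SO2, and S-alkylation by the soft primary bromide 13 (SN2 at C15) gives the unsymmetrical sulfone.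

Step 17
Reactants: 27 TBS-protected C3-dioxolane bis(C20-allyl) sulfone
Product: 30 TBS-protected C3-dioxolane of the target, via C15 bromo sulfone 28 (not isolated), via episulfone 29 (not isolated)
Conditions: CBr2F2, KOH/Al2O3, t-BuOH/CH2Cl2, 0 °C → rt, dark, argon
Reagents that add atoms: none
Why: KOH removes a proton at C15, the more acidic of the two sulfone α-positions because its anion is also a trienolate of the C8 ketone, and bromine transfer from CBr2F2 gives α-bromo sulfone 28 (bromination at C15' would converge on the same ring). A second deprotonation at C15' and intramolecular SN2 displacement of bromide (3-exo-tet) close episulfone 29, which loses SO2 cheletropically to leave C15=C15', so no ring survives. This is the Ramberg–Bäcklund olefination with in situ halogenation, the closest known case being the conversion of diallylic sulfones into conjugated trienes in polyene synthesis. No stereocentre remains in the product; the E alkene is expected because base equilibrates the episulfone to its trans isomer before extrusion and the extended polyene is the thermodynamic product, and any 15Z share should isomerise on gentle warming. The step needs halogenation and carbanion formation only at C15 and C15': ring A has its C3 ketone masked so C2–H2 is not enolisable, the C8 ketone has no α-hydrogen, and the silyl ether keeps the C3' oxygen away from base and difluorocarbene.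

Step 18
Reactants: 30 TBS-protected C3-dioxolane of the target
Product: 31 target carotenoid CNP0205386.1
Conditions: 1 M aq HCl, THF, 0 °C → rt, dark, argon
Reagents that add atoms: water, O
Why: Acid hydrolysis cleaves the dioxolane (returning the C3 enone) and the TBS ether in one operation; the C3' carbinol lies between two CH2 groups and cannot ionise, the C8 divinyl ketone would need far stronger acid to cyclise, and no stereocentre is touched.

Compound list
1 | ketoisophorone (2,6,6-trimethylcyclohex-2-ene-1,4-dione) | CC1=CC(=O)CC(C)(C)C1=O | starting material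
2 | ketoisophorone 4-(ethylene ketal), 7,9,9-trimethyl-1,4-dioxaspiro[4.5]dec-6-en-8-one | CC1=CC2(OCCO2)CC(C)(C)C1=O | intermediate
3 | (E)-3-methylpent-2-en-4-yn-1-ol | C#C/C(C)=C/CO | starting material
4 | dilithium alkoxide-acetylide of 3 | [Li]OC/C=C(C)/C#C[Li] | intermediate
5 | racemic 8-[(E)-5-hydroxy-3-methylpent-3-en-1-yn-1-yl]-7,9,9-trimethyl-1,4-dioxaspiro[4.5]dec-6-en-8-ol (C6 carbinol unassigned) | CC1=CC2(OCCO2)CC(C)(C)C1(O)C#C/C(C)=C/CO | intermediate
6 | (E)-5-hydroxy-3-methyl-1-[(Z)-7,9,9-trimethyl-1,4-dioxaspiro[4.5]dec-6-en-8-ylidene]pent-3-en-2-one (6Z,9E) | CC1=CC2(OCCO2)CC(C)(C)/C1=C/C(=O)/C(C)=C/CO | intermediate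
7 | (E)-3-methyl-4-oxo-5-[(Z)-7,9,9-trimethyl-1,4-dioxaspiro[4.5]dec-6-en-8-ylidene]pent-2-enal | CC1=CC2(OCCO2)CC(C)(C)/C1=C/C(=O)/C(C)=C/C=O | intermediate
8 | (E)-4-chloro-3-methylbut-2-en-1-yl acetate | CC(=O)OC/C=C(C)/CCl | starting material
9 | [(E)-4-acetoxy-2-methylbut-2-en-1-yl]tributylphosphonium chloride | CC(=O)OC/C=C(C)/C[P+](CCCC)(CCCC)CCCC.[Cl-] | intermediate
10 | tributylphosphonium ylide of 9 | CC(=O)OC/C=C(C)/C=P(CCCC)(CCCC)CCCC | intermediate
11 | ring A C20 acetate, (2E,4E,6E)-3,7-dimethyl-8-oxo-9-[(Z)-7,9,9-trimethyl-1,4-dioxaspiro[4.5]dec-6-en-8-ylidene]nona-2,4,6-trien-1-yl acetate | CC1=CC2(OCCO2)CC(C)(C)/C1=C/C(=O)/C(C)=C/C=C/C(C)=C/COC(C)=O | intermediate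
12 | ring A C20 alcohol, (3E,5E,7E)-9-hydroxy-3,7-dimethyl-1-[(Z)-7,9,9-trimethyl-1,4-dioxaspiro[4.5]dec-6-en-8-ylidene]nona-3,5,7-trien-2-one | CC1=CC2(OCCO2)CC(C)(C)/C1=C/C(=O)/C(C)=C/C=C/C(C)=C/CO | intermediate
13 | ring A C20 bromide, (3E,5E,7E)-9-bromo-3,7-dimethyl-1-[(Z)-7,9,9-trimethyl-1,4-dioxaspiro[4.5]dec-6-en-8-ylidene]nona-3,5,7-trien-2-one | CC1=CC2(OCCO2)CC(C)(C)/C1=C/C(=O)/C(C)=C/C=C/C(C)=C/CBr | intermediate
14 | (4R,6R)-4-hydroxy-2,2,6-trimethylcyclohexanone (actinol) | O=C1[C@H](C)C[C@@H](O)CC1(C)C | starting material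
15 | (4R,6R)-4-(tert-butyldimethylsilyloxy)-2,2,6-trimethylcyclohexanone | O=C1[C@H](C)C[C@@H](O[Si](C)(C)C(C)(C)C)CC1(C)C | intermediate
16 | lithium enolate of 15 (tetrasubstituted) | [Li]OC1=C(C)C[C@@H](O[Si](C)(C)C(C)(C)C)CC1(C)C | intermediate
17 | (R)-4-(tert-butyldimethylsilyloxy)-2,6,6-trimethylcyclohex-1-en-1-yl trifluoromethanesulfonate | FC(F)(F)S(=O)(=O)OC1=C(C)C[C@@H](O[Si](C)(C)C(C)(C)C)CC1(C)C | intermediate
18 | (E)-5-[(R)-4-(tert-butyldimethylsilyloxy)-2,6,6-trimethylcyclohex-1-en-1-yl]-3-methylpent-2-en-4-yn-1-ol | OC/C=C(\C)C#CC1=C(C)C[C@@H](O[Si](C)(C)C(C)(C)C)CC1(C)C | intermediate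
19 | (E)-5-[(R)-4-(tert-butyldimethylsilyloxy)-2,6,6-trimethylcyclohex-1-en-1-yl]-3-methylpent-2-en-4-ynal | O=C/C=C(\C)C#CC1=C(C)C[C@@H](O[Si](C)(C)C(C)(C)C)CC1(C)C | intermediate
20 | ethyl (E)-4-(diethoxyphosphoryl)-3-methylbut-2-enoate (triethyl 3-methyl-4-phosphonocrotonate) | CCOC(=O)/C=C(C)/CP(=O)(OCC)OCC | starting material
21 | lithium salt of the C4 carbanion of 20 (delocalised phosphonate anion) | [Li+].CCOC(=O)/C=C(C)/[CH-]P(=O)(OCC)OCC | intermediate
22 | ring B C20 ethyl ester, ethyl (2E,4E,6E)-9-[(R)-4-(tert-butyldimethylsilyloxy)-2,6,6-trimethylcyclohex-1-en-1-yl]-3,7-dimethylnona-2,4,6-trien-8-ynoate | CCOC(=O)/C=C(C)/C=C/C=C(\C)C#CC1=C(C)C[C@@H](O[Si](C)(C)C(C)(C)C)CC1(C)C | intermediate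
23 | ring B C20 alcohol, (2E,4E,6E)-9-[(R)-4-(tert-butyldimethylsilyloxy)-2,6,6-trimethylcyclohex-1-en-1-yl]-3,7-dimethylnona-2,4,6-trien-8-yn-1-ol | OC/C=C(C)/C=C/C=C(\C)C#CC1=C(C)C[C@@H](O[Si](C)(C)C(C)(C)C)CC1(C)C | intermediate
24 | ring B C20 bromide (C15' bromide of 23) | BrC/C=C(C)/C=C/C=C(\C)C#CC1=C(C)C[C@@H](O[Si](C)(C)C(C)(C)C)CC1(C)C | intermediate
25 | ring B C20 sulfone ester, methyl 3-(C20-allylsulfonyl)propanoate | COC(=O)CCS(=O)(=O)C/C=C(C)/C=C/C=C(\C)C#CC1=C(C)C[C@@H](O[Si](C)(C)C(C)(C)C)CC1(C)C | intermediate
26 | ring B C20 sodium allylsulfinate | [Na+].[O-]S(=O)C/C=C(C)/C=C/C=C(\C)C#CC1=C(C)C[C@@H](O[Si](C)(C)C(C)(C)C)CC1(C)C | intermediate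
27 | bis(C20-allyl) sulfone: C15–SO2–C15' bridge, ring A C3 dioxolane, 6Z, C8 ketone, ring B (3'R)-OTBS, 7',8'-alkyne, all other chain alkenes E | CC1=CC2(OCCO2)CC(C)(C)/C1=C/C(=O)/C(C)=C/C=C/C(C)=C/CS(=O)(=O)C/C=C(C)/C=C/C=C(\C)C#CC1=C(C)C[C@@H](O[Si](C)(C)C(C)(C)C)CC1(C)C | intermediate
28 | C15-bromo derivative of sulfone 27 (C15 configuration not controlled) | CC1=CC2(OCCO2)CC(C)(C)/C1=C/C(=O)/C(C)=C/C=C/C(C)=C/C(Br)S(=O)(=O)C/C=C(C)/C=C/C=C(\C)C#CC1=C(C)C[C@@H](O[Si](C)(C)C(C)(C)C)CC1(C)C | intermediate
29 | episulfone (thiirane 1,1-dioxide spanning C15 and C15', trans after base equilibration, absolute configuration not controlled) | CC1=CC2(OCCO2)CC(C)(C)/C1=C/C(=O)/C(C)=C/C=C/C(C)=C/C1C(/C=C(C)/C=C/C=C(\C)C#CC3=C(C)C[C@@H](O[Si](C)(C)C(C)(C)C)CC3(C)C)S1(=O)=O | intermediate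
30 | TBS-protected C3-dioxolane of the target (C15=C15' E) | CC1=CC2(OCCO2)CC(C)(C)/C1=C/C(=O)/C(C)=C/C=C/C(C)=C/C=C/C=C(C)/C=C/C=C(\C)C#CC1=C(C)C[C@@H](O[Si](C)(C)C(C)(C)C)CC1(C)C | intermediate
31 | CNP0205386.1: ring A 3-oxo-4-ene with exocyclic (6Z)-C6=C7, C8 ketone, all-E chain, 7',8'-alkyne, (3'R)-hydroxy ring B | CC1=CC(=O)CC(C)(C)/C1=C/C(=O)/C(C)=C/C=C/C(C)=C/C=C/C=C(C)/C=C/C=C(\C)C#CC1=C(C)C[C@@H](O)CC1(C)C | target

Total step count: 18 steps.
Longest linear sequence: 11 steps (14 → 15 → 17 → 18 → 19 → 22 → 23 → 24 → 25 → 27 → 30 → 31, steps 8–18).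

Steps most likely to fail

1. Step 17. Halogenation may not stop at one bromine on the doubly activated C15, or may occur along the trienolate at C9, C11 or C13. Hydroxide may also degrade the polyenone before the three-membered ring closes, and the new alkene may form with a large Z share. The fallback makes the same C15=C15' bond by Wittig olefination instead of sulfur extrusion. It sets out from 24 and 12. Bromide 24 with PPh3 in CH2Cl2 should give ring B C20 triphenylphosphonium bromide F1. Alcohol 12 with MnO2 in CH2Cl2 should give ring A C20 aldehyde F2. F1 and F2 with NaOMe in CH2Cl2/MeOH, followed by gentle heating to isomerise the 15Z share, should give 30, where the route is rejoined.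

2. Step 3. The gold catalyst may engage the free allylic hydroxyl or the dioxolane, the vinylallene intermediate may cyclise in a Nazarov manner, and the C6=C7 isomer distribution may be unfavourable or hard to separate. The fallback masks the primary alcohol and uses an oxo-metal ester [3,3] shift that involves no cationic intermediate. It sets out from 3 and 2. Silylation of 3 (TBSCl, imidazole) gives enyne silyl ether F3. Its lithium acetylide F4 (n-BuLi, THF, −78 °C) adds to 2 to give silyl carbinol F5. Heating F5 with VO(OSiPh3)3 (cat.) and Ph3SiOH in xylene should give silyl enone F6 as its thermodynamic C6=C7 mixture, from which the 6Z isomer is separated. Bu4NF/AcOH in THF then returns the route at 6.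

3. Step 6. The acetoxy-bearing ylide may lose acetate by 1,4-elimination, or may deprotonate the C9 methyl of the ene-dione aldehyde instead of adding to it, and E selectivity at C11=C12 may be incomplete. The fallback reverses the polarity so that a keto-stabilised, E-selective ylide sits on the ring A piece. It sets out from 6. An Appel reaction (CBr4, PPh3) gives ring A C15 bromide F7. PPh3 in CH2Cl2 gives ring A C15 triphenylphosphonium bromide F8. NaOMe in MeOH/CH2Cl2 forms keto-stabilised ylide F9, which should condense with commercial (E)-4-acetoxy-2-methylbut-2-enal (CC(=O)OC/C=C(C)/C=O) to give acetate 11. The same methoxide cleaves the acetate, so the route is rejoined at 12.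

Further compounds
F1 | step 17 | ring B C20 triphenylphosphonium bromide | [Br-].C(/C=C(C)/C=C/C=C(\C)C#CC1=C(C)C[C@@H](O[Si](C)(C)C(C)(C)C)CC1(C)C)[P+](c1ccccc1)(c1ccccc1)c1ccccc1
F2 | step 17 | ring A C20 aldehyde | CC1=CC2(OCCO2)CC(C)(C)/C1=C/C(=O)/C(C)=C/C=C/C(C)=C/C=O
F3 | step 3 | (E)-tert-butyldimethyl[(3-methylpent-2-en-4-yn-1-yl)oxy]silane | C#C/C(C)=C/CO[Si](C)(C)C(C)(C)C
F4 | step 3 | lithium acetylide of F3 | [Li]C#C/C(C)=C/CO[Si](C)(C)C(C)(C)C
F5 | step 3 | racemic C6 propargylic carbinol with C11 silyl ether | CC1=CC2(OCCO2)CC(C)(C)C1(O)C#C/C(C)=C/CO[Si](C)(C)C(C)(C)C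
F6 | step 3 | (6Z,9E) ring A C15 dienone C11 silyl ether | CC1=CC2(OCCO2)CC(C)(C)/C1=C/C(=O)/C(C)=C/CO[Si](C)(C)C(C)(C)C
F7 | step 6 | ring A C15 allylic bromide | CC1=CC2(OCCO2)CC(C)(C)/C1=C/C(=O)/C(C)=C/CBr
F8 | step 6 | ring A C15 triphenylphosphonium bromide | CC1=CC2(OCCO2)CC(C)(C)/C1=C/C(=O)/C(C)=C/C[P+](c1ccccc1)(c1ccccc1)c1ccccc1.[Br-]
F9 | step 6 | keto-stabilised ring A C15 ylide | CC1=CC2(OCCO2)CC(C)(C)/C1=C/C(=O)/C(C)=C/C=P(c1ccccc1)(c1ccccc1)c1ccccc1
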